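## Retrosynthetic overview

1. Target ⇒ bis-MOM chalcone ⇒ Claisen–Schmidt disconnection of the enone C=C into a 3-alkylated 2,4-bis(methoxymethoxy)acetophenone and 4-hydroxybenzaldehyde.
2. Acetyl group ⇒ ortho-lithiation and Weinreb acetylation of a mirror-symmetric 2-alkylresorcinol bis-MOM ether that already carries the finished (R)-side chain.
3. Key disconnection, carbinol C–C(=CH2): an (S)-α-carbamoyloxy carbanion (sparteine lithiation, then zinc) acts as a carbinol carbon of reversed polarity and is coupled with the enol triflate of 6-methylhept-5-en-2-one. Two carbonyl-type acceptor carbons are joined and the (R)-centre is set in the same step.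
4. The carbamate comes from resorcinol (bis-MOM ether, C2-lithiation, ethylene oxide, carbamoyl chloride); the triflate comes from sulcatone.
5. No ring is formed: ring A is bought as resorcinol and ring B as 4-hydroxybenzaldehyde.

Assumption: the descriptor in the target SMILES corresponds to the (R)-carbinol; numbered compounds are those that supply carbon to the target and what is made from them, while auxiliary reagents are given by name and SMILES in the steps.

## Route

Step 1
Reactants: 1 resorcinol
Product: 2 1,3-bis(methoxymethoxy)benzene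
Conditions: MOMCl (2.5 equiv), iPr2NEt (3 equiv), CH2Cl2, 0 °C → rt, 12 h
Reagents that add atoms: chloromethyl methyl ether (MOMCl), COCCl
Why: Double O-alkylation of the phenol (MOM acetal protection) gives ethers that survive organolithium and hydride reagents and later act as ortho-directing groups.

Step 2
Reactants: 2 1,3-bis(methoxymethoxy)benzene; 3 ethylene oxide
Product: 6 2-[2,6-bis(methoxymethoxy)phenyl]ethyl N,N-diisopropylcarbamate, via 2,6-bis(methoxymethoxy)phenyllithium 4 (not isolated), via lithium 2-[2,6-bis(methoxymethoxy)phenyl]ethoxide 5 (not isolated)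
Conditions: nBuLi (1.1 equiv), THF, 0 °C, 1 h; ethylene oxide (1.5 equiv), −78 °C → rt; then iPr2NCOCl (1.3 equiv), reflux, 16 h
Reagents that add atoms: N,N-diisopropylcarbamoyl chloride, CC(C)N(C(C)C)C(Cl)=O
Why: Directed ortho-metalation at the doubly activated C2 between the two OMOM groups, SN2 opening of ethylene oxide by the aryllithium, and O-carbamoylation of the resulting lithium alkoxide in the same flask.

Step 3
Reactants: 7 6-methylhept-5-en-2-one (sulcatone)
Product: 9 6-methylhepta-1,5-dien-2-yl trifluoromethanesulfonate, via lithium 6-methylhepta-1,5-dien-2-olate 8 (not isolated)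
Conditions: LiN(iPr)2 (1.1 equiv), THF, −78 °C, 1 h; PhNTf2 (1.05 equiv), −78 → 0 °C
Reagents that add atoms: N-phenylbis(trifluoromethanesulfonimide), O=S(=O)(N(c1ccccc1)S(=O)(=O)C(F)(F)F)C(F)(F)F
Why: Kinetic deprotonation at −78 °C takes a methyl hydrogen (about 9:1 over the methylene side) and O-sulfonylation of the terminal enolate gives the 1,1-disubstituted enol triflate (enol triflate formation), the minor internal isomer being removed by chromatography.

Step 4
Reactants: 6 2-[2,6-bis(methoxymethoxy)phenyl]ethyl N,N-diisopropylcarbamate; 9 6-methylhepta-1,5-dien-2-yl trifluoromethanesulfonate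
Product: 12 (2R)-1-[2,6-bis(methoxymethoxy)phenyl]-7-methyl-3-methylideneoct-6-en-2-yl N,N-diisopropylcarbamate, via (S)-α-lithio carbamate 10 (not isolated), via (S)-α-chlorozincio carbamate 11 (not isolated)
Conditions: sBuLi (1.3 equiv), (−)-sparteine (1.3 equiv), Et2O, −78 °C, 5 h; ZnCl2 (1.5 equiv, in THF), −78 °C → rt; 9 (1.5 equiv), Pd(OAc)2 (5 mol%), tBu3P·HBF4 (10 mol%), rt → 40 °C, 16 h
Reagents that add atoms: none
Why: Proposed new method: sBuLi/(−)-sparteine removes the pro-S α-hydrogen of the carbamate (Hoppe asymmetric deprotonation) to give a configurationally stable α-oxy carbanion, that is a carbinol carbon of reversed polarity (an acyl-anion equivalent at the alcohol oxidation level), Li-to-Zn exchange and the Negishi coupling both go with retention, so the carbinol carbon is joined to the ketone-derived alkenyl triflate carbon and the (R)-centre is set directly (expected er about 95:5); the closest known reactions are the sparteine-lithiation/ZnCl2/Pd(OAc)2–tBu3P α-arylation of O-alkyl carbamates and the α-arylation and α-vinylation of N-Boc-pyrrolidine with aryl and alkenyl bromides, and the alkenyl triflate should couple at least as readily because it adds quickly to zerovalent palladium in the presence of the LiCl formed in situ while carbamate chelation holds back β-hydride elimination.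

Step 5
Reactants: 12 (2R)-1-[2,6-bis(methoxymethoxy)phenyl]-7-methyl-3-methylideneoct-6-en-2-yl N,N-diisopropylcarbamate
Product: 13 (2R)-1-[2,6-bis(methoxymethoxy)phenyl]-7-methyl-3-methylideneoct-6-en-2-ol
Conditions: LiAlH4 (4 equiv), THF, reflux, 12 h; aqueous work-up
Reagents that add atoms: none
Why: Hydride attack at the carbamate carbonyl (reductive cleavage of a Hoppe carbamate) frees the alcohol without touching the C–O bond of the stereocentre, and MOM acetals and isolated alkenes are inert to LiAlH4.

Step 6
Reactants: 13 (2R)-1-[2,6-bis(methoxymethoxy)phenyl]-7-methyl-3-methylideneoct-6-en-2-ol; 14 N-methoxy-N-methylacetamide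
Product: 16 1-{3-[(2R)-2-hydroxy-7-methyl-3-methylideneoct-6-en-1-yl]-2,4-bis(methoxymethoxy)phenyl}ethan-1-one, via dilithiated alcohol 15 (not isolated)
Conditions: nBuLi (2.3 equiv), TMEDA (2.3 equiv), THF, −20 → 0 °C, 2 h; 14 (1.5 equiv), −78 → 0 °C; H2O
Reagents that add atoms: none
Why: Directed ortho-metalation: the first equivalent of nBuLi makes the alkoxide, the second lithiates ortho to an OMOM group (the two free ortho positions are equivalent by symmetry), and the aryllithium is acylated by the Weinreb amide, whose chelated tetrahedral adduct stops at the ketone.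

Step 7
Reactants: 16 1-{3-[(2R)-2-hydroxy-7-methyl-3-methylideneoct-6-en-1-yl]-2,4-bis(methoxymethoxy)phenyl}ethan-1-one; 17 4-hydroxybenzaldehyde
Product: 18 (2E)-1-{3-[(2R)-2-hydroxy-7-methyl-3-methylideneoct-6-en-1-yl]-2,4-bis(methoxymethoxy)phenyl}-3-(4-hydroxyphenyl)prop-2-en-1-one
Conditions: KOH (10 equiv, 50% aq.), EtOH, rt → 40 °C, 24–48 h; AcOH to pH 6
Reagents that add atoms: none
Why: Claisen–Schmidt (crossed aldol) condensation of the methyl ketone enolate with the non-enolisable aldehyde and E1cB dehydration give the thermodynamically preferred E-enone, the protected 2′-oxygen rules out flavanone closure, and the carbinol centre has no acidifying neighbour and cannot epimerise.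

Step 8
Reactants: 18 (2E)-1-{3-[(2R)-2-hydroxy-7-methyl-3-methylideneoct-6-en-1-yl]-2,4-bis(methoxymethoxy)phenyl}-3-(4-hydroxyphenyl)prop-2-en-1-one
Product: 19 (2E)-1-{2,4-dihydroxy-3-[(2R)-2-hydroxy-7-methyl-3-methylideneoct-6-en-1-yl]phenyl}-3-(4-hydroxyphenyl)prop-2-en-1-one
Conditions: HCl (about 0.3 M in MeOH), 40 °C, 1–3 h (TLC control); NaHCO3
Reagents that add atoms: none
Why: Acid-catalysed transacetalisation of the two aryl MOM ethers with methanol (acetal cleavage) under dilute, short conditions of the kind that spare prenyl-type alkenes and chalcones, leaving the stereocentre untouched.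

## Compound list

1 | resorcinol (benzene-1,3-diol) | Oc1cccc(O)c1 | starting material
2 | 1,3-bis(methoxymethoxy)benzene | COCOc1cccc(OCOC)c1 | intermediate
3 | ethylene oxide (oxirane) | C1CO1 | starting material
4 | 2,6-bis(methoxymethoxy)phenyllithium | [Li]c1c(OCOC)cccc1OCOC | intermediate
5 | lithium 2-[2,6-bis(methoxymethoxy)phenyl]ethoxide | [Li]OCCc1c(OCOC)cccc1OCOC | intermediate
6 | 2-[2,6-bis(methoxymethoxy)phenyl]ethyl N,N-diisopropylcarbamate | CC(C)N(C(C)C)C(=O)OCCc1c(OCOC)cccc1OCOC | intermediate
7 | 6-methylhept-5-en-2-one (sulcatone) | CC(=O)CCC=C(C)C | starting material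
8 | lithium 6-methylhepta-1,5-dien-2-olate | C=C(O[Li])CCC=C(C)C | intermediate
9 | 6-methylhepta-1,5-dien-2-yl trifluoromethanesulfonate | C=C(CCC=C(C)C)OS(=O)(=O)C(F)(F)F | intermediate
10 | (1S)-2-[2,6-bis(methoxymethoxy)phenyl]-1-lithioethyl N,N-diisopropylcarbamate, present as its (−)-sparteine complex | CC(C)N(C(C)C)C(=O)O[C@@H]([Li])Cc1c(OCOC)cccc1OCOC | intermediate
11 | (1S)-2-[2,6-bis(methoxymethoxy)phenyl]-1-(chlorozincio)ethyl N,N-diisopropylcarbamate | CC(C)N(C(C)C)C(=O)O[C@@H]([Zn]Cl)Cc1c(OCOC)cccc1OCOC | intermediate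
12 | (2R)-1-[2,6-bis(methoxymethoxy)phenyl]-7-methyl-3-methylideneoct-6-en-2-yl N,N-diisopropylcarbamate | C=C(CCC=C(C)C)[C@H](OC(=O)N(C(C)C)C(C)C)Cc1c(OCOC)cccc1OCOC | intermediate
13 | (2R)-1-[2,6-bis(methoxymethoxy)phenyl]-7-methyl-3-methylideneoct-6-en-2-ol | C=C(CCC=C(C)C)[C@H](O)Cc1c(OCOC)cccc1OCOC | intermediate
14 | N-methoxy-N-methylacetamide | CON(C)C(C)=O | starting material
15 | dilithio derivative of 13 (lithium alkoxide, lithium at the ring carbon ortho to OMOM) | C=C(CCC=C(C)C)[C@H](O[Li])Cc1c(OCOC)ccc([Li])c1OCOC | intermediate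
16 | 1-{3-[(2R)-2-hydroxy-7-methyl-3-methylideneoct-6-en-1-yl]-2,4-bis(methoxymethoxy)phenyl}ethan-1-one | C=C(CCC=C(C)C)[C@H](O)Cc1c(OCOC)ccc(C(C)=O)c1OCOC | intermediate
17 | 4-hydroxybenzaldehyde | O=Cc1ccc(O)cc1 | starting material
18 | (2E)-1-{3-[(2R)-2-hydroxy-7-methyl-3-methylideneoct-6-en-1-yl]-2,4-bis(methoxymethoxy)phenyl}-3-(4-hydroxyphenyl)prop-2-en-1-one | C=C(CCC=C(C)C)[C@H](O)Cc1c(OCOC)ccc(C(=O)/C=C/c2ccc(O)cc2)c1OCOC | intermediate
19 | (2E)-1-{2,4-dihydroxy-3-[(2R)-2-hydroxy-7-methyl-3-methylideneoct-6-en-1-yl]phenyl}-3-(4-hydroxyphenyl)prop-2-en-1-one | C=C(CCC=C(C)C)[C@H](O)Cc1c(O)ccc(C(=O)/C=C/c2ccc(O)cc2)c1O | target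

## Step count and risks

Total step count: 8. Longest linear sequence: 7 steps (steps 1, 2, 4, 5, 6, 7, 8 from resorcinol); step 3 is a one-step side branch.

**Step 4 (key coupling).** sBuLi may metalate the ring ortho to OMOM or the benzylic CH2 instead of the carbamate α-position. The hindered secondary zinc reagent 11 may also transmetalate slowly or lose the stereocentre by β-hydride elimination on palladium. The fallback sets out from 2. Compounds 4 and 5 are formed as in step 2 but quenched with water to isolate 2-[2,6-bis(methoxymethoxy)phenyl]ethanol F1. Dess–Martin periodinane (NaHCO3, CH2Cl2, 0 °C) oxidises it to 2-[2,6-bis(methoxymethoxy)phenyl]acetaldehyde F2. F2 and triflate 9 are then joined in an asymmetric Nozaki–Hiyama–Kishi reaction (CrCl2, NiCl2 cat., Kishi-type chiral oxazoline–sulfonamide ligand in the enantiomeric form that gives the (R)-carbinol, Et3N, THF/MeCN, rt). This gives alcohol 13 directly, so the route is rejoined at 13 and step 5 falls away.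

**Step 6 (ring acetylation).** The crowded aryllithium 15 may deprotonate the enolisable acetamide 14 instead of adding to it, returning 13. The fallback sets out from 13 and generates 15 as before, but acylates it with the non-enolisable (E)-N-methoxy-3-[4-(methoxymethoxy)phenyl]-N-methylprop-2-enamide F3. F3 is made in one operation from commercial 4-(methoxymethoxy)benzaldehyde and diethyl [2-(methoxy(methyl)amino)-2-oxoethyl]phosphonate (NaH, THF, Horner–Wadsworth–Emmons). The acylation installs the whole cinnamoyl unit and gives (2E)-1-{3-[(2R)-2-hydroxy-7-methyl-3-methylideneoct-6-en-1-yl]-2,4-bis(methoxymethoxy)phenyl}-3-[4-(methoxymethoxy)phenyl]prop-2-en-1-one F4. Methanolic HCl as in step 8 then removes the three MOM groups, so the route is rejoined at 19 and step 7 falls away.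

**Step 8 (final deprotection).** Acid can add methanol or a phenol across the alkenes (chroman formation), ionise the allylic alcohol, or close the freed 2′-hydroxychalcone to the flavanone. The fallback sets out from 16 and removes the MOM groups before the enone exists, with ZnBr2/nPrSH (CH2Cl2, 0 °C, 10 min). This thiol-assisted Lewis-acid cleavage is fast and non-protic but could not be used on the chalcone because the thiol would add to the enone. It gives 1-{2,4-dihydroxy-3-[(2R)-2-hydroxy-7-methyl-3-methylideneoct-6-en-1-yl]phenyl}ethan-1-one F5. Claisen–Schmidt condensation of unprotected F5 with 17 (KOH, 60% aq., EtOH, rt, 48–72 h) then gives the target, so the route is rejoined at 19; a lower yield is expected for this condensation.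

## Further compounds

F1 | step 4 | 2-[2,6-bis(methoxymethoxy)phenyl]ethanol | OCCc1c(OCOC)cccc1OCOC
F2 | step 4 | 2-[2,6-bis(methoxymethoxy)phenyl]acetaldehyde | O=CCc1c(OCOC)cccc1OCOC
F3 | step 6 | (E)-N-methoxy-3-[4-(methoxymethoxy)phenyl]-N-methylprop-2-enamide | CON(C)C(=O)/C=C/c1ccc(OCOC)cc1
F4 | step 6 | (2E)-1-{3-[(2R)-2-hydroxy-7-methyl-3-methylideneoct-6-en-1-yl]-2,4-bis(methoxymethoxy)phenyl}-3-[4-(methoxymethoxy)phenyl]prop-2-en-1-one | C=C(CCC=C(C)C)[C@H](O)Cc1c(OCOC)ccc(C(=O)/C=C/c2ccc(OCOC)cc2)c1OCOC
F5 | step 8 | 1-{2,4-dihydroxy-3-[(2R)-2-hydroxy-7-methyl-3-methylideneoct-6-en-1-yl]phenyl}ethan-1-one | C=C(CCC=C(C)C)[C@H](O)Cc1c(O)ccc(C(C)=O)c1O
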